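Does more reagent in the second phase keep giving more free target at 15 min, or does the last step up give less? If you repeat these flasks, the thing to watch is when substrate disappears from teal.

| flask | substrate | reagent in the second phase | remark | time | volume of the second phase over the first |
|---|---|---|---|---|---|
| Friday's | 0.075 M | 0.50 equiv | run made earlier |  |  |
| Tuesday's | 0.025 M | 0.50 equiv | run made earlier |  |  |
| amber | 0.050 M | 0.500 equiv |  | 15 min | 1.0 |
| blue | 0.050 M | 1.00 equiv |  | 15 min | 1.0 |
| teal | 0.050 M | 2.00 equiv |  | 15 min | 1.0 |

- Friday's (time / min: target / %, substrate / %): 1.00: 8.9, 90.7; 3.00: 15.6, 75.5; 6.00: 14.3, 62.2; 10.0: 9.6, 54.9
- Tuesday's (time / min: target / %, substrate / %): 1.00: 8.0, 91.8; 3.00: 14.2, 77.4; 6.00: 15.8, 66.3; 10.0: 11.5, 57.1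

(readings scatter by 1 percentage point)

- charges count per volume of the first phase; a concentration in a rate is the amount of a species over the volume of its own phase; every rate counts per litre of the first phase
- the numbers in the tables scatter with a standard deviation of 1 percentage point
- the earlier runs hold the two phases in the same ratio of volumes as the flask asked about
- a reading or a percentage of target counts all its forms, free or not
- the concentration of target that is asked is that of its free form alone
- "hardly changes" means that all values lie within two and a half points (for a concentration: within two and a half percent of the largest)

- [target] (only what is free in solution, in the first phase) at the end for amber, blue, teal, in this order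
- the course of these numbers from the first flask to the last (falls all the way / falls, then rises / rises, then falls / rises all the way / hardly changes)

I turn the question round: for [target] to keep rising, teal must end above blue. From Tuesday's run to Friday's the charge of substrate grows 3.00 times, yet substrate at 6.00 min differs by 4.1 percentage points, and both runs head for the floor of 50% that their reagent allows. So I take the reaction of substrate with reagent as fast and the crossing of reagent out of the second phase as the rate-limiting step, one substrate going per reagent crossed. Substrate above the floor then measures uncrossed reagent, which gives 0.235 min⁻¹ on Friday and 0.187 min⁻¹ on Tuesday, with a mean of 0.211 min⁻¹. I carry the crossing half-life, the time in which uncrossed reagent falls to half of itself: 3.29 min.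

Teal charges 2.00 equiv, so by this reckoning its substrate is used up after one crossing half-life, and target then has 11.7 min with no feed. Blue keeps feeding for 4.56 half-lives. Without any loss of target, this reckoning has blue make 95.8% of its charge of substrate into target and teal the full charge, so teal's lead is 4.22% of that charge. But target falls between 6.00 min and 10.0 min in both runs even while being fed, at a net rate, read from the two runs, of 0.0895 min⁻¹. With that loss, and an equal free share in each flask, I reckon blue over teal at 1.27, and blue at twice amber: the row rises, then falls.

The forecast gives 0.0026 M, 0.0052 M and 0.0018 M, so rises, then falls, reasoning that “the step looks limited by transfer of reagent”; its blue over teal is 2.89, larger than mine.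

The flasks give 0.00201 M, 0.00385 M and 0.00295 M, so rises, then falls, with blue over teal at 1.31.

    substrate + reagent in the reaction phase → target (k = 4.79 L mol⁻¹ s⁻¹)
    target ⇌ isomer of the product (K = 3.07, k = 0.00466 s⁻¹)
    target ⇌ product in the second phase, rate k3*([target] - [product in the second phase]/K3) per volume of the first phase (partition coefficient = 0.790, kL = 0.0261 s⁻¹)
    reagent in the reaction phase ⇌ reagent in the second phase, rate k4*([reagent in the reaction phase] - [reagent in the second phase]/K4) per volume of the first phase (partition coefficient = 5.50, kL = 0.0238 s⁻¹)
    target → decomposed product (k = 0.00456 s⁻¹)

In teal, substrate stands at 0% by 7.50 min, while reagent in the second phase stays at 42.3% of its own charge. In amber, the crossing half-life leaves 20.6% of the charge of reagent uncrossed at 7.50 min, and the flask then holds reagent in the second phase at 18.1% of its own charge.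

Readings and results were generated by integration for substances that don't exist; scatter was added.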